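# Proposed synthesis of (−)-epicatechin 3-O-(3-hydroxy-4,5-dimethoxybenzoate) (CNP0331021.1)

## Analysis of the target

Target 17 is the C3 ester of (−)-epicatechin with 3-hydroxy-4,5-dimethoxybenzoic acid. It is a flavan: the phloroglucinol-type ring A is fused to the dihydropyran ring C (O1, C2, C3, C4, C4a, C8a), the catechol ring B sits on C2, and the aroyloxy group sits on C3. There are two adjacent stereocentres, C2 (R) and C3 (R), and the ring B aryl group and the C3 oxygen are cis on ring C. The five free phenols, above all the catechol, are prone to oxidation, so they are best carried as benzyl ethers until the last step. The C2–O1 bond is a benzylic ether para to a ring B oxygen, so C2 can epimerise by ring opening under acid or hot base. Ring A is strongly nucleophilic at C6 and C8, which limits the use of cationic chemistry. The difficulty is the cis-2,3 arrangement as a single enantiomer: hydroboration of a 2-aryl chromene adds H and B syn and therefore gives the trans series, and closures through a C2 cation also favour trans. The strategy rests on the fact that C2 (bearing ring B) and the oxygenated C3 are the two carbons of the enol ether C2=C3 of a 4H-chromene made of rings A and C. Adding the C2–C1' bond and a boron surrogate for the C3 oxygen to one face of that flat alkene creates both centres, cis, in one step.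

## Retrosynthetic reasoning

**17 ⇒ 16.** The five O–benzyl bonds are cut last. All phenols, including the one on the benzoate, then stay masked through every basic, oxidative and acylating step, and one hydrogenolysis that leaves the aryl ester and the methyl ethers alone releases 17.

**16 ⇒ 11 + 15.** The ester C(=O)–O bond at C3 is cut. Acylation on oxygen cannot disturb C3, the route becomes convergent, and the acid part enters as acid chloride 15 with its own phenol benzylated. Chloride 15 goes back through acid 14 and benzyl ester 13 to the commercial acid 12.

**11 ⇒ 10.** The C3–O bond is traced back to a C3–B bond. Oxidation of a secondary alkyl boronate moves C3 from boron to oxygen with retention, so the cis relationship in 10 becomes the cis relationship in 11. Boronate 10 is (2S,3R) although its atoms sit exactly as in (2R,3R)-11: with boron on C3, the ring B carbon outranks C3 at C2, so the C2 descriptor changes without any change in geometry.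

**10 ⇒ 7 + 8 + 9.** This is the key disconnection: the C2–C1' bond and the C3–B bond are removed together, which leaves the achiral chromene 7, the ring B bromide 8 and diboron 9. It is made here because no other cut creates both stereocentres in one event from a flat precursor while bringing in ring B as a simple aryl bromide. The forward reaction must add boron to C3 and the aryl group to C2 on the same face, and must choose one of the two enantiotopic faces of 7.

**7 ⇒ 5 ⇒ 4 ⇒ 3 ⇒ 1 + 2.** The enol ether C2=C3 of 7 comes from lactol 5 by loss of the C2 hydroxyl through its sulfonate 6. Lactol 5 is the half-reduced form of lactone 4, and the benzyl ethers of 4 are put onto the dihydroxy lactone 3. Lactone 3 is cut at C4–C4a and at the acyl–O1 bond into 1 and 2. The threefold symmetry of 1 makes the site of the C–C bond formation unambiguous.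

## Alternatives that were turned down

**Alternative 1: oxa-Diels–Alder of an ortho-quinone methide with a Z-enol ester.**
- Disconnection and key step: O1–C2 and C3–C4 are cut. The salicyl alcohol A2 would lose water under a chiral phosphoric acid to give the ortho-quinone methide A3, which would add to the Z-enol ester A4 to give A1. A1 is the same compound as 16.
- For: it is the most convergent plan. Ring C, both stereocentres and the complete ester would arise in one metal-free step, leaving only the hydrogenolysis. On step economy it beats the chosen route.
- Against: A3 has no substituent on its methylene carbon, so it is short-lived and prone to self-condensation, and it offers the chiral acid little to hold. In A4 the acyloxy group lowers the nucleophilicity of the alkene and polarises it against the para-benzyloxyphenyl group, so the required regiochemistry (the CH2 of A3 to the acyloxy carbon) is not assured. If the addition is stepwise through a benzylic cation stabilised by the para oxygen, bond rotation would break the link between the Z geometry and the cis product. A4 must also be made Z-selectively.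
- Comparison: the chosen route is longer after its key step, but its cis relationship comes from a syn addition to a ring alkene that cannot rotate, and its regiochemistry does not depend on two opposing donor groups.

**Alternative 2: six-endo epoxide–arene Friedel–Crafts closure of ring C.**
- Disconnection and key step: C4–C4a is cut. The threo epoxide A5 would be activated by Sc(OTf)3, and the ring A carbon ortho to the ether oxygen would attack the terminal epoxide carbon to give A6. A6 is the same compound as 11.
- For: both stereocentres are in place before the closure and are not touched by it. Ring A is symmetric, so only one kind of ortho carbon can attack. Attack at the unhindered terminal carbon gives the six-membered ring. All the reaction types are known, and on paper A6 is reached in fewer steps than 11 is here. On precedent and step count this alternative is stronger.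
- Against: the C–O bond at the future C2 of A5 is a para-alkoxybenzyl aryl ether, which a Lewis acid can ionise as easily as it activates the epoxide, and that would cost the C2 configuration or the ether itself. The epoxide can also rearrange by hydride shift. Making A5 needs an etherification with inversion at an electron-rich benzylic carbinol next to an epoxide, where partial ionisation erodes purity, and usually a kinetic resolution that discards half of the material.
- Comparison: the chosen route never exposes a configured C2 to a Lewis acid, because the C2–aryl bond is formed under basic, non-ionising conditions, and both centres come from an achiral precursor without resolution.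

**Alternative 3: aryl–oxygen coupling closing ring C with retention.**
- Disconnection and key step: O1–C8a is cut. The free benzylic hydroxyl of the bromoarene A7 would couple with its own aryl bromide under CuI, 3,4,7,8-tetramethyl-1,10-phenanthroline and Cs2CO3 to give the methoxymethyl ether A8.
- For: it is the most conservative plan. The C2–O bond is not broken, so retention is certain. The two centres would come from an asymmetric dihydroxylation of an E-alkene, whose syn diol maps directly onto the cis series and whose facial sense is predictable. On stereochemical certainty it is stronger than the chosen route.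
- Against: the two secondary hydroxyls of the diol must be told apart so that only the C3 oxygen carries the methoxymethyl group, which costs protecting-group steps. A secondary benzylic alkoxide couples slowly with an electron-rich, ortho-substituted aryl bromide, and at the temperature needed it can be oxidised at copper. After closure the methoxymethyl group must come off under acid, next to the acid-labile C2–O1 bond, before acylation and hydrogenolysis. The linear sequence is the longest of the four plans.
- Comparison: the chosen route forms the C2–aryl bond and both centres in one catalytic step on a chromene that is four steps from commercial material. The price is an unprecedented key step, for which a fallback is given below.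

Key step: step 5

Assumption: the face chosen by a chiral carbene–copper boryl on this new alkene class cannot be predicted with confidence. NHC* stands for (4S,5S)-1,3-bis(2-isopropylphenyl)-4,5-diphenylimidazolidin-2-ylidene or its (4R,5R) mirror image, and the route is written for whichever enantiomer delivers the (2S,3R)-boronate 10.

Remark: flavan numbering is used throughout (O1, C2, C3, C4 in ring C; C4a to C8a in ring A; C1' to C6' in ring B).

## Route

Step 1
Reactants: 1 phloroglucinol; 2 acrylic acid
Product: 3 5,7-dihydroxychroman-2-one
Conditions: Amberlyst-15, toluene, reflux (Dean–Stark), 1 in excess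
Reagents that add atoms: none
Why: Acid-catalysed Friedel–Crafts conjugate addition of the very electron-rich arene to acrylic acid, followed by lactonisation onto the neighbouring hydroxyl, should close the dihydrocoumarin; the symmetry of 1 leaves only one possible site, and an excess of 1 suppresses a second annulation.

Step 2
Reactants: 3 5,7-dihydroxychroman-2-one
Product: 4 5,7-bis(benzyloxy)chroman-2-one
Conditions: BnBr, K2CO3 (anhydrous), acetone, 50 °C
Reagents that add atoms: benzyl bromide, BrCc1ccccc1
Why: Williamson etherification of the two phenols; dry carbonate in acetone at moderate temperature should alkylate on oxygen while the exclusion of water keeps the aryl lactone closed.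

Step 3
Reactants: 4 5,7-bis(benzyloxy)chroman-2-one
Product: 5 5,7-bis(benzyloxy)chroman-2-ol (lactol, racemic at C2)
Conditions: i-Bu2AlH (1.1 equiv), CH2Cl2, −78 °C; aqueous potassium sodium tartrate
Reagents that add atoms: none
Why: Half-reduction of a lactone: the tetrahedral aluminium alkoxide is stable at −78 °C and gives the lactol only on work-up; the benzyl ethers are inert, and the new hemiacetal centre is uncontrolled but is destroyed in step 4.

Step 4
Reactants: 5 5,7-bis(benzyloxy)chroman-2-ol
Product: 7 5,7-bis(benzyloxy)-4H-chromene, via lactol mesylate 6 (not isolated)
Conditions: MsCl, Et3N (excess), CH2Cl2, 0 °C → reflux; chromatography on Et3N-deactivated silica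
Reagents that add atoms: methanesulfonyl chloride, CS(=O)(=O)Cl (its atoms are held only in 6 and are lost again on the way to 7)
Why: Sulfonylation of the hemiacetal hydroxyl, ionisation to the aryl oxocarbenium ion and loss of the C3 proton to the amine is the standard dehydration of a lactol to a cyclic enol ether; the excess amine keeps the medium basic, which should protect the acid-labile enol ether and the nucleophilic ring A.

Step 5
Reactants: 7 5,7-bis(benzyloxy)-4H-chromene; 8 4-bromo-1,2-bis(benzyloxy)benzene; 9 bis(pinacolato)diboron
Product: 10 (2S,3R)-5,7-bis(benzyloxy)-2-[3,4-bis(benzyloxy)phenyl]-3-(4,4,5,5-tetramethyl-1,3,2-dioxaborolan-2-yl)chroman (cis)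
Conditions: (NHC*)CuCl (10 mol %), Pd(OAc)2 (3 mol %), RuPhos (6 mol %), NaOt-Bu (1.5 equiv), toluene/THF, 0 °C → rt, 8 added slowly
Reagents that add atoms: none
Why: Proposed new method: the chiral monovalent copper tert-butoxide formed from (NHC*)CuCl and NaOt-Bu should react with 9 to give the copper boryl, which adds syn across C2=C3 of 7 with boron on C3 and copper on the oxygen-bearing C2; the alkylcopper then passes C2 with retention to the arylpalladium bromide formed from 8 and zerovalent palladium (from Pd(OAc)2 and RuPhos, reduced in the flask), and reductive elimination forms C2–C1' on the face that already carries boron. The closest known reaction type is the copper/palladium co-catalysed enantioselective syn-arylboration of indenes and 1,2-dihydronaphthalenes with aryl bromides and B2pin2; what is new is the alkene class, an aryl enol ether without styrene conjugation. No ring is closed: rings A and C are already present in 7, and the step makes one skeletal bond (C2–C1') and the C3–B bond. Both stereocentres come from the single syn addition to a flat, achiral alkene: the chiral carbene on copper selects the face in the borylcupration, which fixes C3 and, through the cis C–Cu bond, C2, and the cis relationship is kept because transmetallation of a non-benzylic secondary alkylcopper and the reductive elimination should both run with retention. The required regiochemistry (boron to C3) rests on the substrate: copper should prefer C2, where the inductive pull of the aryloxy oxygen stabilises the carbon–metal bond and where the bulky (NHC)Cu fragment meets less hindrance than next to the benzylic CH2. After the syn addition the only hydrogen on C3 is trans to the metal, so beta-hydride elimination at the palladium stage cannot compete with reductive elimination. The step also needs the borylcupration of this electron-rich alkene to outrun direct borylation of 8 and Heck arylation of 7, which is why 8 is added slowly and the copper loading is kept high.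

Step 6
Reactants: 10 (2S,3R)-cis-3-boryl chroman
Product: 11 (2R,3R)-5,7-bis(benzyloxy)-2-[3,4-bis(benzyloxy)phenyl]chroman-3-ol (5,7,3',4'-tetra-O-benzyl-(−)-epicatechin)
Conditions: NaBO3·4H2O, THF/H2O, rt
Reagents that add atoms: sodium perborate, [Na+].[O-]OB=O (used as its tetrahydrate)
Why: Oxidation of a secondary alkyl boronate: C3 migrates from boron to the peroxide oxygen with retention, so the cis pair is kept; the weakly basic perborate is chosen over alkaline peroxide to avoid base-induced loss of the beta-aryloxy group from the boronate.

Step 7
Reactants: 12 3-hydroxy-4,5-dimethoxybenzoic acid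
Product: 13 benzyl 3-(benzyloxy)-4,5-dimethoxybenzoate
Conditions: BnBr (2.5 equiv), K2CO3, DMF, 60 °C
Reagents that add atoms: benzyl bromide, BrCc1ccccc1
Why: Williamson etherification of the phenol together with alkylation of the carboxylate; both oxygen nucleophiles are benzylated under the same conditions.

Step 8
Reactants: 13 benzyl 3-(benzyloxy)-4,5-dimethoxybenzoate
Product: 14 3-(benzyloxy)-4,5-dimethoxybenzoic acid
Conditions: LiOH, THF/MeOH/H2O, 50 °C; then aqueous HCl
Reagents that add atoms: lithium hydroxide, [Li+].[OH-]
Why: Saponification of the benzyl ester by acyl–oxygen cleavage; the aryl benzyl ether and the methyl ethers are stable to hydroxide.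

Step 9
Reactants: 14 3-(benzyloxy)-4,5-dimethoxybenzoic acid
Product: 15 3-(benzyloxy)-4,5-dimethoxybenzoyl chloride
Conditions: (COCl)2, DMF (cat.), CH2Cl2, 0 °C → rt; evaporate and use crude
Reagents that add atoms: oxalyl chloride, ClC(=O)C(Cl)=O
Why: Acid chloride formation through the chloroiminium species from DMF; the by-products are gases, so the crude chloride can go straight into step 10.

Step 10
Reactants: 11 tetra-O-benzyl-(−)-epicatechin; 15 3-(benzyloxy)-4,5-dimethoxybenzoyl chloride
Product: 16 (2R,3R)-5,7-bis(benzyloxy)-2-[3,4-bis(benzyloxy)phenyl]chroman-3-yl 3-(benzyloxy)-4,5-dimethoxybenzoate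
Conditions: Et3N, DMAP, CH2Cl2, 0 °C → rt
Reagents that add atoms: none
Why: DMAP-catalysed acylation through the N-acylpyridinium ion should esterify the hindered pseudoaxial C3 hydroxyl; the reaction takes place at oxygen, so neither C3 nor C2 is touched.

Step 11
Reactants: 16 pentabenzyl ester
Product: 17 (2R,3R)-2-(3,4-dihydroxyphenyl)-5,7-dihydroxychroman-3-yl 3-hydroxy-4,5-dimethoxybenzoate
Conditions: H2 (1 atm), Pd(OH)2/C, THF/MeOH, rt; work-up under argon
Reagents that add atoms: none
Why: Hydrogenolysis of the five aryl benzyl ethers; the aryl ester and the methyl ethers are inert, and the cyclic benzylic C2–O1 bond is cleaved much more slowly than the benzyl ethers, so the reaction is stopped once hydrogen uptake ends.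

## Compound list

1 | phloroglucinol (benzene-1,3,5-triol) | Oc1cc(O)cc(O)c1 | starting material
2 | acrylic acid | C=CC(=O)O | starting material
3 | 5,7-dihydroxychroman-2-one | O=C1CCc2c(O)cc(O)cc2O1 | intermediate
4 | 5,7-bis(benzyloxy)chroman-2-one | O=C1CCc2c(OCc3ccccc3)cc(OCc3ccccc3)cc2O1 | intermediate
5 | 5,7-bis(benzyloxy)chroman-2-ol (racemic at C2) | OC1CCc2c(OCc3ccccc3)cc(OCc3ccccc3)cc2O1 | intermediate
6 | 5,7-bis(benzyloxy)chroman-2-yl methanesulfonate (racemic, not isolated) | CS(=O)(=O)OC1CCc2c(OCc3ccccc3)cc(OCc3ccccc3)cc2O1 | intermediate
7 | 5,7-bis(benzyloxy)-4H-chromene | C1=COc2cc(OCc3ccccc3)cc(OCc3ccccc3)c2C1 | intermediate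
8 | 4-bromo-1,2-bis(benzyloxy)benzene | Brc1ccc(OCc2ccccc2)c(OCc2ccccc2)c1 | starting material
9 | bis(pinacolato)diboron | CC1(C)OB(OC1(C)C)B1OC(C)(C)C(C)(C)O1 | starting material
10 | (2S,3R)-5,7-bis(benzyloxy)-2-[3,4-bis(benzyloxy)phenyl]-3-(4,4,5,5-tetramethyl-1,3,2-dioxaborolan-2-yl)chroman (cis) | CC1(C)OB(OC1(C)C)[C@@H]1Cc2c(OCc3ccccc3)cc(OCc3ccccc3)cc2O[C@@H]1c1ccc(OCc2ccccc2)c(OCc2ccccc2)c1 | intermediate
11 | (2R,3R)-5,7-bis(benzyloxy)-2-[3,4-bis(benzyloxy)phenyl]chroman-3-ol (cis) | O[C@@H]1Cc2c(OCc3ccccc3)cc(OCc3ccccc3)cc2O[C@@H]1c1ccc(OCc2ccccc2)c(OCc2ccccc2)c1 | intermediate
12 | 3-hydroxy-4,5-dimethoxybenzoic acid | COc1cc(C(=O)O)cc(O)c1OC | starting material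
13 | benzyl 3-(benzyloxy)-4,5-dimethoxybenzoate | COc1cc(C(=O)OCc2ccccc2)cc(OCc2ccccc2)c1OC | intermediate
14 | 3-(benzyloxy)-4,5-dimethoxybenzoic acid | COc1cc(C(=O)O)cc(OCc2ccccc2)c1OC | intermediate
15 | 3-(benzyloxy)-4,5-dimethoxybenzoyl chloride | COc1cc(C(Cl)=O)cc(OCc2ccccc2)c1OC | intermediate
16 | (2R,3R)-5,7-bis(benzyloxy)-2-[3,4-bis(benzyloxy)phenyl]chroman-3-yl 3-(benzyloxy)-4,5-dimethoxybenzoate | COc1cc(C(=O)O[C@@H]2Cc3c(OCc4ccccc4)cc(OCc4ccccc4)cc3O[C@@H]2c2ccc(OCc3ccccc3)c(OCc3ccccc3)c2)cc(OCc2ccccc2)c1OC | intermediate
17 | (2R,3R)-2-(3,4-dihydroxyphenyl)-5,7-dihydroxychroman-3-yl 3-hydroxy-4,5-dimethoxybenzoate | COc1cc(C(=O)O[C@@H]2Cc3c(O)cc(O)cc3O[C@@H]2c2ccc(O)c(O)c2)cc(O)c1OC | target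

## Step count and risk

Total step count: 11. Longest linear sequence: 8 steps (steps 1 to 6, then 10 and 11, from phloroglucinol). The acid branch (steps 7 to 9) joins at step 10.

**Step 5 (key step, the only step on new ground).**
- What may go wrong: the copper boryl may add too slowly to an enol ether that lacks styrene conjugation, so that direct borylation of 8, Heck arylation of 7 or protonation of the alkylcopper takes over. The borylcupration may also run with the opposite regiochemistry, after which copper on C3 can expel the ring oxygen and open ring C. Face selection may be poor on an alkene whose two carbons differ only by O against CH2. Finally, the alkoxide may trigger loss of the beta-aryloxy group from the product boronate.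
- Fallback by known chemistry, from lactone 4 and bromide 8, returning at 11: bromine–lithium exchange on 8 (n-BuLi, THF, −78 °C) and addition of the aryllithium to 4 should give the hemiketal 5,7-bis(benzyloxy)-2-[3,4-bis(benzyloxy)phenyl]chroman-2-ol F1, which is in equilibrium with its open hydroxy ketone. Dehydration with pyridinium p-toluenesulfonate in warm toluene gives the flav-2-ene 5,7-bis(benzyloxy)-2-[3,4-bis(benzyloxy)phenyl]-4H-chromene F2. Asymmetric hydroboration with monoisopinocampheylborane (the enantiomer that leads to the 2R series) and oxidation with NaBO3 adds H and B syn and therefore gives the trans alcohol (2R,3S)-5,7-bis(benzyloxy)-2-[3,4-bis(benzyloxy)phenyl]chroman-3-ol F3. Dess–Martin oxidation gives the ketone (2R)-5,7-bis(benzyloxy)-2-[3,4-bis(benzyloxy)phenyl]chroman-3-one F4. Reduction with LiBH(s-Bu)3 in THF at −78 °C, with hydride arriving on the face away from the C2 aryl group, returns the cis alcohol 11.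
- Cost of the fallback: five steps replace steps 5 and 6, and the enantiomeric purity then depends on the hydroboration and on the ketone not enolising towards C2.

**Step 4 (dehydration to 7).**
- What may go wrong: ionisation at C2 places an oxocarbenium ion beside a very nucleophilic ring A, so intermolecular Friedel–Crafts alkylation (oligomerisation) can compete with proton loss. The phenol of the open hydroxy-aldehyde tautomer may be sulfonylated instead of the hemiacetal hydroxyl. The enol ether may hydrolyse on silica.
- Fallback, from lactol 5, returning at 7: the leaving group is installed first as a stable, purifiable acetal. Methanol with catalytic pyridinium p-toluenesulfonate at rt should give 5,7-bis(benzyloxy)-2-methoxychroman F5, in which the oxocarbenium ion is trapped at once by the solvent. F5 is then treated with TMSOTf and i-Pr2NEt in CH2Cl2 at −20 °C, which eliminates methanol at low temperature in the presence of base and releases 7 immediately before step 5.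

**Step 2 (benzylation of 3).**
- What may go wrong: carbonate, adventitious hydroxide or a phenoxide of a second molecule may open the aryl lactone, after which the freed carboxylate and phenol are benzylated as well. The phloroglucinol-type ring may also be alkylated on carbon at C6 or C8.
- Fallback, from 3, returning at 4: the bond-forming event is changed from phenoxide alkylation under base to a Mitsunobu etherification (BnOH, PPh3, diisopropyl azodicarboxylate, THF, 0 °C → rt). No phenoxide or carbonate then meets the lactone, and alkylation on carbon is not expected. No new compound is formed on the way.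

**Step 11 (global hydrogenolysis).**
- What may go wrong: removal of five benzyl groups may stall part-way. Forcing it may cleave the benzylic C2–O1 bond and open ring C. The liberated catechol may oxidise in air during work-up.
- Fallback, from 16, returning at 17: non-reductive debenzylation with BCl3 and pentamethylbenzene as cation scavenger in CH2Cl2 at −78 °C cleaves aryl benzyl ethers without hydrogen and leaves the aryl ester intact. No new compound is formed on the way.

## Further compounds

F1 | step 5 | 5,7-bis(benzyloxy)-2-[3,4-bis(benzyloxy)phenyl]chroman-2-ol (racemic hemiketal) | OC1(c2ccc(OCc3ccccc3)c(OCc3ccccc3)c2)CCc2c(OCc3ccccc3)cc(OCc3ccccc3)cc2O1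
F2 | step 5 | 5,7-bis(benzyloxy)-2-[3,4-bis(benzyloxy)phenyl]-4H-chromene | C1=C(c2ccc(OCc3ccccc3)c(OCc3ccccc3)c2)Oc2cc(OCc3ccccc3)cc(OCc3ccccc3)c2C1
F3 | step 5 | (2R,3S)-5,7-bis(benzyloxy)-2-[3,4-bis(benzyloxy)phenyl]chroman-3-ol (trans) | O[C@H]1Cc2c(OCc3ccccc3)cc(OCc3ccccc3)cc2O[C@@H]1c1ccc(OCc2ccccc2)c(OCc2ccccc2)c1
F4 | step 5 | (2R)-5,7-bis(benzyloxy)-2-[3,4-bis(benzyloxy)phenyl]chroman-3-one | O=C1Cc2c(OCc3ccccc3)cc(OCc3ccccc3)cc2O[C@@H]1c1ccc(OCc2ccccc2)c(OCc2ccccc2)c1
F5 | step 4 | 5,7-bis(benzyloxy)-2-methoxychroman (racemic) | COC1CCc2c(OCc3ccccc3)cc(OCc3ccccc3)cc2O1
F0 | step 2 | none | none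
F0 | step 11 | none | none
A1 | alternative 1 | (2R,3R)-5,7-bis(benzyloxy)-2-[3,4-bis(benzyloxy)phenyl]chroman-3-yl 3-(benzyloxy)-4,5-dimethoxybenzoate | COc1cc(C(=O)O[C@@H]2Cc3c(OCc4ccccc4)cc(OCc4ccccc4)cc3O[C@@H]2c2ccc(OCc3ccccc3)c(OCc3ccccc3)c2)cc(OCc2ccccc2)c1OC
A2 | alternative 1 | 3,5-bis(benzyloxy)-2-(hydroxymethyl)phenol | OCc1c(O)cc(OCc2ccccc2)cc1OCc1ccccc1
A3 | alternative 1 | 3,5-bis(benzyloxy)-6-methylidenecyclohexa-2,4-dien-1-one | C=C1C(=O)C=C(OCc2ccccc2)C=C1OCc1ccccc1
A4 | alternative 1 | (Z)-2-[3,4-bis(benzyloxy)phenyl]ethenyl 3-(benzyloxy)-4,5-dimethoxybenzoate | COc1cc(C(=O)O/C=C\c2ccc(OCc3ccccc3)c(OCc3ccccc3)c2)cc(OCc2ccccc2)c1OC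
A5 | alternative 2 | (2R)-2-[(R)-[3,4-bis(benzyloxy)phenyl][3,5-bis(benzyloxy)phenoxy]methyl]oxirane | O1[C@@H]([C@H](Oc2cc(OCc3ccccc3)cc(OCc3ccccc3)c2)c2ccc(OCc3ccccc3)c(OCc3ccccc3)c2)C1
A6 | alternative 2 | (2R,3R)-5,7-bis(benzyloxy)-2-[3,4-bis(benzyloxy)phenyl]chroman-3-ol | O[C@@H]1Cc2c(OCc3ccccc3)cc(OCc3ccccc3)cc2O[C@@H]1c1ccc(OCc2ccccc2)c(OCc2ccccc2)c1
A7 | alternative 3 | (1R,2R)-1-[3,4-bis(benzyloxy)phenyl]-3-[2,4-bis(benzyloxy)-6-bromophenyl]-2-(methoxymethoxy)propan-1-ol | COCO[C@H](Cc1c(OCc2ccccc2)cc(OCc2ccccc2)cc1Br)[C@H](O)c1ccc(OCc2ccccc2)c(OCc2ccccc2)c1
A8 | alternative 3 | (2R,3R)-5,7-bis(benzyloxy)-2-[3,4-bis(benzyloxy)phenyl]-3-(methoxymethoxy)chroman | COCO[C@@H]1Cc2c(OCc3ccccc3)cc(OCc3ccccc3)cc2O[C@@H]1c1ccc(OCc2ccccc2)c(OCc2ccccc2)c1
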